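The earlier runs and the new flask are calculated on assumed constants; the scatter is artificial.

Z in the cedar flask read 40%, 38% and 41% from 25.0 min on, so the thing to watch is the pool s = cE + cZ, which the step to D drains.

| flask | E | remark | time |
|---|---|---|---|
| cedar | 0.80 M | the very flask that is asked about, followed so far |  |
| elm | 0.54 M | run made earlier |  |
| flask | 0.80 M |  | 50 min |

| run | time / min | Z / % | E / % |
|---|---|---|---|
| cedar | 12.0 | 32 | 35 |
| cedar | 25.0 | 40 | 23 |
| cedar | 40.0 | 38 | 13 |
| cedar | 50.0 | 41 | 13 |
| elm | 4.00 | 18 | 66 |
| elm | 12.0 | 36 | 39 |
| elm | 25.0 | 44 | 24 |
| elm | 40.0 | 46 | 24 |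

(readings scatter by 2 percentage points)

- grey: at 50 min add E, 50.0% of the amount charged, then wait 1.5 h
- blue: at 50 min take out 90% of the Z then present, then wait 1.5 h
- ochre: change nothing and wait 1.5 h more

- percent here means E units held: one D counts as two
- what is taken out of Z is counted as made
- what may be going on: E <-> Z; 2 E -> D
- additions bring no volume worth counting

- Z, in percent of the E first charged, at 50 min
- what to do for the largest gain in Z; "none" if nothing gains more than 2 percentage points (grey / blue / ochre / none)
- Z present, with what was taken out counted in, in percent of the E first charged, after blue
- Z present, with what was taken out counted in, in percent of the E first charged, after ochre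

I took E and Z to keep a steady ratio (a pre-equilibrium) and read E's share of the pool over cedar's last three readings as 0.292. Treating the pool as all E in elm's first reading, and scaling by the charge, gave a bare constant of 0.0705 min⁻¹ for cedar. D takes E in pairs, so the pool's fall goes with its square, and its reciprocal climbs in a straight line with time, s counted as a fraction of the charge. I call that slope, bare times share squared, 0.00600 min⁻¹, the drain constant.

Turned round: from s = 54.0% I reckoned Z at 38.3%, and for waiting to cost less than 2 percentage points of Z, the product x of drain constant, s and time had to stay below 0.0552. Cedar stood above that at 0.292, so ochre loses, ending at 29.6%.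

Blue cuts s to 19.6%, and my total came to 47.0%. The line gave grey 47.2%, but it counts added E as already in its share. Just after the addition I reckoned the loss at 0.0305 min⁻¹, against 0.00649 min⁻¹ by the line, so I put blue first.

The forecast gave 41% now, blue as best, 48% after blue and 33% after ochre, each above mine, and said “Blue narrowly beats grey”.

The flask gave 40.0%, with blue best at 7.7 points against 5.1 points for grey and −9.2 points for ochre, then 47.7% after blue and 30.9% after ochre.

    E ⇌ Z (K = 2.30, k = 0.00100 s⁻¹)
    2 E → D (k = 7.90 × 10⁻⁴ L mol⁻¹ s⁻¹)

By 5.00 min half of D's turnover up to 50 min was done, while E stood at 57.0%; E and Z relaxed by their own step with a half-life of 8.05 min, short against 50 min. Then the pool drained, and untouched cedar held Z 15.5% at 500 min, against 15.6% from the drain constant. The neighbour flask with 1.4 M of E, its constant scaled with the charge to 0.0105 min⁻¹ on cedar's intercept, reckoned 34.1% and held Z 31.5%.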